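**Strategy.** Everything rests on cutting ring A (C1, C10, C11, C12, C13, C14) at C1–C10 and C13–C14: an enantioselective Diels–Alder reaction between 5-silyloxy-4-methyl-2-pyrone and methacrolein makes both bonds, the C1 quaternary centre and C10 at once. It exploits that C9 is cis to the C15 methyl and that C12, C13 and C14 are oxygenated: the pyrone carbonyl becomes C9, its bridging oxygen gives a C13 hydroxyl that is later eliminated to the C13=C14 olefin, and the enol ether sets C11 and C12 by hydrogenation. L-Malate delivers C7, C8 and C17–C19; diene–ene metathesis closes the ten-membered ring, and chlorine enters last.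

Key step: step 5

Remark: locants C1–C20 are briarane numbers of the target and β is the face of the C15 methyl group; the (S)-configured oxazaborolidinium catalyst is assumed to expose the enal face that leads to 7, its enantiomer being used otherwise.

Step 1
Reactants: 1 methyl 3-methylfuran-2-carboxylate
Product: 2 (3-methylfuran-2-yl)methanol
Conditions: LiAlH4, Et2O, 0 °C
Reagents that add atoms: none
Why: Hydride reduction of the ester gives the primary furfuryl alcohol; no stereocentre is involved.

Step 2
Reactants: 2 (3-methylfuran-2-yl)methanol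
Product: 3 6-hydroxy-4-methyl-2H-pyran-3(6H)-one
Conditions: mCPBA, CH2Cl2, 0 °C
Reagents that add atoms: mCPBA, O=C(OO)c1cccc(Cl)c1
Why: Achmatowicz oxidative ring expansion of the furfuryl alcohol gives the hydroxypyranone, whose racemic lactol centre is destroyed in step 3.

Step 3
Reactants: 3 6-hydroxy-4-methyl-2H-pyran-3(6H)-one
Product: 4 4-methyl-2H-pyran-2,5(6H)-dione
Conditions: PhI(OAc)2, TEMPO (cat.), CH2Cl2, 25 °C
Reagents that add atoms: none
Why: Oxoammonium-mediated lactol-to-lactone oxidation leaves the enone untouched and gives the keto tautomer of the 5-hydroxy-2-pyrone.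

Step 4
Reactants: 4 4-methyl-2H-pyran-2,5(6H)-dione
Product: 5 5-(tert-butyldimethylsilyloxy)-4-methyl-2H-pyran-2-one
Conditions: TBSOTf, Et3N, CH2Cl2, 0 °C
Reagents that add atoms: TBSOTf, CC(C)(C)[Si](C)(C)OS(=O)(=O)C(F)(F)F
Why: Silyl enol ether formation at the C5 ketone is driven by aromatisation to the 2-pyrone.

Step 5
Reactants: 5 5-(tert-butyldimethylsilyloxy)-4-methyl-2H-pyran-2-one; 6 methacrolein
Product: 7 endo-formyl 2-oxabicyclo[2.2.2]octenone cycloadduct
Conditions: (S)-o-tolyl oxazaborolidine from (S)-diphenylprolinol (20 mol %), Tf2NH (16 mol %), CH2Cl2, −78 to −40 °C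
Reagents that add atoms: none
Why: Proposed new method: the cationic oxazaborolidine binds the formyl oxygen of 6 and the electron-rich silyloxy pyrone adds in an asynchronous [4+2] cycloaddition (C13–C14 bond leading, then C1–C10), the closest known reactions being thermal Diels–Alder additions of 2-pyrones to acrylic dienophiles and oxazaborolidinium-catalysed Diels–Alder reactions of 2-methylacrolein with cyclic dienes. Ring A is closed by an intermolecular suprafacial [4+2] cycloaddition and emerges as the cyclohexene of a 2-oxabicyclo[2.2.2]octenone. C10 and C13 are fixed relative to each other by the lactone bridge, C1 relative to them by the endo position of the formyl group, and the absolute sense by the catalyst, which shields one face of the bound s-trans enal. Regioselectivity is needed (pyrone C6, the future C13, to the methylene carbon; pyrone C3, the future C10, to the quaternary carbon) and is secured by the C5 silyloxy donor, which makes C6 the nucleophilic terminus. Endo selectivity is needed and is secured because the exo methyl faces a lactone bridge without hydrogens, whereas an endo methyl would clash with the C4 methyl and C5 silyloxy groups of the diene.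

Step 6
Reactants: 7 endo-formyl cycloadduct
Product: 8 methyl 3-(tert-butyldimethylsilyloxy)-6-formyl-4-hydroxy-2,6-dimethylcyclohex-2-ene-1-carboxylate
Conditions: K2CO3 (cat.), MeOH, −10 °C
Reagents that add atoms: methanol, CO
Why: Transesterification opens the strained bridged lactone to the C9 methyl ester and the 13β-hydroxyl with retention at C10 and C13, the low temperature avoiding epimerisation of the activated C10–H.

Step 7
Reactants: 8 hydroxy ester silyl enol ether
Product: 9 methyl 3-(tert-butyldimethylsilyloxy)-6-formyl-4-hydroxy-2,6-dimethylcyclohexane-1-carboxylate (all-β substituents, α-formyl)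
Conditions: H2 (50 bar), 5% Rh on Al2O3, EtOAc, 25 °C
Reagents that add atoms: none
Why: Heterogeneous hydrogenation of the tetrasubstituted silyl enol ether adds both hydrogens syn from the α face, the β face being flanked by the C9 ester, the 13-hydroxyl and the C15 methyl, which sets C11 (methyl β) and C12 (silyloxy β) together.

Step 8
Reactants: 9 saturated hydroxy ester
Product: 10 methyl 5-(tert-butyldimethylsilyloxy)-2-formyl-2,6-dimethylcyclohex-3-ene-1-carboxylate
Conditions: Burgess reagent, toluene, 70 °C
Reagents that add atoms: none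
Why: Burgess dehydration is a syn elimination, and only C14 carries a hydrogen cis to the 13β-sulfamate (H-12 is α), so the C13=C14 olefin forms regiospecifically.

Step 9
Reactants: 10 cyclohexene aldehyde ester
Product: 11 13α,14α-epoxy aldehyde ester
Conditions: DMDO, acetone, −20 to 0 °C
Reagents that add atoms: dimethyldioxirane, CC1(C)OO1
Why: Dioxirane epoxidation occurs on the α face, anti to the allylic 12β-silyloxy group and the β-oriented C15, C20 and ester groups, and is faster than oxidation of the hindered aldehyde.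

Step 10
Reactants: 11 epoxy aldehyde ester
Product: 12 C2 allylic alcohol (both C2 epimers)
Conditions: CH2=CHMgBr, THF, −78 °C
Reagents that add atoms: vinylmagnesium bromide, C=C[Mg]Br
Why: Grignard 1,2-addition is chemoselective for the aldehyde over the hindered ester and the epoxide at low temperature; the epimer mixture is converged in steps 11 and 12.

Step 11
Reactants: 12 C2 allylic alcohol epimers
Product: 13 C2 vinyl ketone
Conditions: Dess–Martin periodinane, NaHCO3, CH2Cl2, 0 °C
Reagents that add atoms: none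
Why: Dess–Martin oxidation converts both epimers into one enone under non-basic conditions that spare the epoxide and the C10 centre.

Step 12
Reactants: 13 C2 vinyl ketone
Product: 14 C2 allylic alcohol of target configuration
Conditions: (S)-2-methyl-CBS-oxazaborolidine (0.5 equiv), catecholborane, toluene, −78 °C
Reagents that add atoms: none
Why: Corey–Bakshi–Shibata reduction adds hydride 1,2 with the quaternary C1 as the large and the vinyl as the small group, so the C2 carbinol is set under reagent control.

Step 13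
Reactants: 14 C2 allylic alcohol
Product: 15 2-O-triethylsilyl ether methyl ester
Conditions: Et3SiOTf, 2,6-lutidine, CH2Cl2, −78 °C
Reagents that add atoms: triethylsilyl triflate, CC[Si](CC)(CC)OS(=O)(=O)C(F)(F)F
Why: Silylation masks the allylic hydroxyl as an ether that survives steps 14 to 23 and leaves with the other silyl groups in step 24.

Step 14
Reactants: 15 2-O-triethylsilyl ether methyl ester
Product: 16 C9 aldehyde
Conditions: iBu2AlH, CH2Cl2, −78 °C; Rochelle salt
Reagents that add atoms: none
Why: Partial ester reduction stops at the aldehyde because the hindered tetrahedral aluminium hemiacetal is stable at −78 °C; the aldehyde is used at once to protect C10.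

Step 15
Reactants: 17 diethyl (S)-malate
Product: 19 diethyl (2S,3R)-2-hydroxy-3-methylbutanedioate, via dilithium alkoxide enolate 18 (not isolated)
Conditions: LiN(iPr)2 (2.2 equiv), THF, −78 to −20 °C; MeI, −78 °C
Reagents that add atoms: methyl iodide, CI
Why: Fráter–Seebach alkylation: the chelated alkoxide enolate is methylated anti to the C–O bond, which fixes C17 relative to C8.

Step 16
Reactants: 19 diethyl (2S,3R)-2-hydroxy-3-methylbutanedioate
Product: 20 (2S,3R)-2-hydroxy-3-methylbutanedioic acid
Conditions: KOH, H2O/EtOH, 0 to 25 °C; then HCl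
Reagents that add atoms: water, O
Why: Saponification of both esters under mild conditions leaves C8 and C17 untouched.

Step 17
Reactants: 20 (2S,3R)-2-hydroxy-3-methylbutanedioic acid
Product: 21 (2R)-2-[(2S,4S)-2-tert-butyl-5-oxo-1,3-dioxolan-4-yl]propanoic acid
Conditions: pivaldehyde, TsOH (cat.), pentane, reflux with water removal
Reagents that add atoms: pivaldehyde, CC(C)(C)C=O
Why: Acid-catalysed acetalisation of the α-hydroxy acid gives the cis dioxolanone (thermodynamic, crystallisable), whose acetal centre stores the C8 configuration.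

Step 18
Reactants: 16 C9 aldehyde; 21 dioxolanone acid
Product: 24 9-O-triethylsilyl aldol acid, via dilithium enolate 22 (not isolated), via bis-silyl adduct 23 (not isolated)
Conditions: LiN(SiMe3)2 (2.2 equiv), THF, −78 °C; add 16; then Et3SiOTf, −78 to −40 °C; aqueous NaHCO3
Reagents that add atoms: triethylsilyl triflate, CC[Si](CC)(CC)OS(=O)(=O)C(F)(F)F
Why: Aldol addition of the dioxolanone enolate (self-regeneration of stereocentres): the aldehyde enters trans to the tert-butyl group so C8 forms with retention, C9 follows Felkin–Anh attack anti to the quaternary C1, and silylation in the flask stops the 9-oxygen from lactonising onto C19.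

Step 19
Reactants: 25 prop-2-yn-1-ol
Product: 27 (Z)-3-iodo-2-methylprop-2-en-1-ol, via vinylmagnesium alkoxide 26 (not isolated)
Conditions: MeMgBr (2.5 equiv), CuI (cat.), THF, −10 to 25 °C; then I2, −78 to 0 °C
Reagents that add atoms: methylmagnesium bromide, C[Mg]Br; iodine, II
Why: Copper-catalysed anti-carbomagnesiation of the propargylic alkoxide gives a chelated vinylmagnesium species, and iodinolysis with retention places iodine cis to the hydroxymethyl group.

Step 20
Reactants: 27 (Z)-3-iodo-2-methylprop-2-en-1-ol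
Product: 28 (Z)-3-iodo-2-methylprop-2-enal
Conditions: MnO2, CH2Cl2, 25 °C
Reagents that add atoms: none
Why: Allylic alcohol oxidation with MnO2 gives the enal without Z-to-E isomerisation.

Step 21
Reactants: 28 (Z)-3-iodo-2-methylprop-2-enal
Product: 29 (Z)-1-iodo-2-methylbuta-1,3-diene
Conditions: Ph3PCH3Br, KOtBu, Et2O, 0 °C
Reagents that add atoms: methylenetriphenylphosphorane, C=P(c1ccccc1)(c1ccccc1)c1ccccc1
Why: Wittig methylenation gives the terminal diene, which is volatile and is used as an ethereal solution.

Step 22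
Reactants: 24 9-O-triethylsilyl aldol acid; 29 (Z)-1-iodo-2-methylbuta-1,3-diene
Product: 31 C7 dienone 8-hydroxy acid, via dienyllithium 30 (not isolated)
Conditions: 29, t-BuLi (2 equiv), Et2O, −78 °C; add to 24 pre-treated with LiN(SiMe3)2 (1 equiv), THF, −78 to −40 °C; aqueous NH4Cl
Reagents that add atoms: none
Why: Iodine–lithium exchange retains the Z geometry and the vinyllithium adds once to the activated acylal carbonyl C7 (lactone-to-ketone addition) while the lithium carboxylate is inert; collapse on work-up releases pivaldehyde and the 8-hydroxyl.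

Step 23
Reactants: 31 C7 dienone 8-hydroxy acid
Product: 33 γ-lactone with silyl-protected C2 C9 C12 oxygens, via dihydroxy acid 32 (not isolated)
Conditions: Zn(BH4)2, Et2O, −30 °C; then aqueous citric acid, 25 °C
Reagents that add atoms: none
Why: Chelation-controlled 1,2-reduction (Cram chelate of the C7 carbonyl and the 8-hydroxyl) delivers hydride from the face of the smaller C17 branch to give the anti 7,8-diol, and the 7-hydroxyl then lactonises onto C19 because the 9-oxygen is silylated.

Step 24
Reactants: 33 silyl-protected γ-lactone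
Product: 34 seco tetraol lactone
Conditions: HF·pyridine, pyridine, THF, 0 to 25 °C
Reagents that add atoms: none
Why: Fluoride-mediated desilylation removes both triethylsilyl ethers and the tert-butyldimethylsilyl ether without touching the epoxide or the lactone.

Step 25
Reactants: 34 seco tetraol lactone
Product: 35 macrocyclic (3Z,5Z)-diene tetraol
Conditions: second-generation Hoveyda–Grubbs catalyst (10 mol %), 1,4-benzoquinone (cat.), CH2Cl2 (1 mM), 40 °C
Reagents that add atoms: none
Why: Ring-closing diene–ene metathesis engages only the two monosubstituted olefins, and the ten-membered ring imposes the Z geometry at C3=C4 next to the preformed Z C5=C6 bond, a closure known for cyclohexane-fused ten-membered carbocycles.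

Step 26
Reactants: 35 macrocyclic diene tetraol
Product: 36 3,4-epoxy tetraol
Conditions: VO(acac)2 (cat.), t-BuOOH (1.1 equiv), CH2Cl2, 0 °C
Reagents that add atoms: tert-butyl hydroperoxide, CC(C)(C)OO
Why: Hydroxyl-directed vanadium-catalysed epoxidation oxidises only the olefin allylic to the free C2 hydroxyl and delivers oxygen syn to it, giving the cis 3,4-epoxide and sparing C5=C6.

Step 27
Reactants: 36 3,4-epoxy tetraol
Product: 37 2,9,12-triacetate
Conditions: Ac2O, pyridine, DMAP (cat.), CH2Cl2, 0 to 25 °C
Reagents that add atoms: acetic anhydride, CC(=O)OC(C)=O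
Why: Acylation esterifies the three secondary hydroxyls while the tertiary 8-hydroxyl stays free.

Step 28
Reactants: 37 2,9,12-triacetate
Product: 38 target (CNP0229305.1)
Conditions: N-chlorosuccinimide (1.1 equiv), PhSeCl (cat.), CH2Cl2, 0 to 25 °C
Reagents that add atoms: N-chlorosuccinimide, O=C1CCC(=O)N1Cl
Why: Ene-type allylic chlorination of the trisubstituted olefin puts chlorine on C6 and moves the double bond to C5=C16; chlorine should enter anti to the allylic C7–O bond in the conformer with H-7 eclipsing the olefin, which gives the 6S centre.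

**Compound list**

1 | methyl 3-methylfuran-2-carboxylate | COC(=O)c1occc1C | starting material
2 | (3-methylfuran-2-yl)methanol | OCc1occc1C | intermediate
3 | 6-hydroxy-4-methyl-2H-pyran-3(6H)-one (racemic lactol) | CC1=CC(O)OCC1=O | intermediate
4 | 4-methyl-2H-pyran-2,5(6H)-dione (keto tautomer of 5-hydroxy-4-methyl-2-pyrone) | CC1=CC(=O)OCC1=O | intermediate
5 | 5-(tert-butyldimethylsilyloxy)-4-methyl-2H-pyran-2-one | CC1=CC(=O)OC=C1O[Si](C)(C)C(C)(C)C | intermediate
6 | methacrolein (2-methylprop-2-enal) | CC(=C)C=O | starting material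
7 | 7-(tert-butyldimethylsilyloxy)-5,8-dimethyl-3-oxo-2-oxabicyclo[2.2.2]oct-7-ene-5-carbaldehyde; bridgeheads are C10 and C13, formyl (C2) endo towards the enol ether bridge, C15 methyl towards the lactone bridge | O=C[C@@]1(C)C[C@@H]2OC(=O)[C@H]1C(C)=C2O[Si](C)(C)C(C)(C)C | intermediate
8 | methyl 3-(tert-butyldimethylsilyloxy)-6-formyl-4-hydroxy-2,6-dimethylcyclohex-2-ene-1-carboxylate; C9 ester, 13-hydroxyl and C15 methyl β, formyl α | O=C[C@]1(C)[C@H](C(C)=C(O[Si](C)(C)C(C)(C)C)[C@@H](O)C1)C(=O)OC | intermediate
9 | methyl 3-(tert-butyldimethylsilyloxy)-6-formyl-4-hydroxy-2,6-dimethylcyclohexane-1-carboxylate; C9 ester, 11-methyl, 12-silyloxy, 13-hydroxyl and C15 methyl all β, formyl α | O=C[C@]1(C)[C@H]([C@@H](C)[C@@H](O[Si](C)(C)C(C)(C)C)[C@@H](O)C1)C(=O)OC | intermediate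
10 | methyl 5-(tert-butyldimethylsilyloxy)-2-formyl-2,6-dimethylcyclohex-3-ene-1-carboxylate (C13=C14 olefin; other centres as in 9) | O=C[C@]1(C)[C@H]([C@@H](C)[C@@H](O[Si](C)(C)C(C)(C)C)C=C1)C(=O)OC | intermediate
11 | 13α,14α-epoxide of 10 | O=C[C@]1(C)[C@H]([C@@H](C)[C@@H](O[Si](C)(C)C(C)(C)C)[C@@H]2O[C@H]12)C(=O)OC | intermediate
12 | allylic alcohol from vinyl addition to the formyl group of 11 (both C2 epimers) | C=CC(O)[C@]1(C)[C@H]([C@@H](C)[C@@H](O[Si](C)(C)C(C)(C)C)[C@@H]2O[C@H]12)C(=O)OC | intermediate
13 | C2 vinyl ketone (prop-2-enoyl group on C1) | C=CC(=O)[C@]1(C)[C@H]([C@@H](C)[C@@H](O[Si](C)(C)C(C)(C)C)[C@@H]2O[C@H]12)C(=O)OC | intermediate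
14 | C2 allylic alcohol with the target arrangement at C2 | C=C[C@@H](O)[C@]1(C)[C@H]([C@@H](C)[C@@H](O[Si](C)(C)C(C)(C)C)[C@@H]2O[C@H]12)C(=O)OC | intermediate
15 | 2-O-triethylsilyl ether of 14 | C=C[C@@H](O[Si](CC)(CC)CC)[C@]1(C)[C@H]([C@@H](C)[C@@H](O[Si](C)(C)C(C)(C)C)[C@@H]2O[C@H]12)C(=O)OC | intermediate
16 | C9 aldehyde corresponding to 15 | C=C[C@@H](O[Si](CC)(CC)CC)[C@]1(C)[C@H]([C@@H](C)[C@@H](O[Si](C)(C)C(C)(C)C)[C@@H]2O[C@H]12)C=O | intermediate
17 | diethyl (S)-malate | CCOC(=O)C[C@H](O)C(=O)OCC | starting material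
18 | dilithium alkoxide enolate of 17 | [Li+].[Li+].CCOC(=O)[C@@H]([O-])C=C([O-])OCC | intermediate
19 | diethyl (2S,3R)-2-hydroxy-3-methylbutanedioate | CCOC(=O)[C@@H](O)[C@@H](C)C(=O)OCC | intermediate
20 | (2S,3R)-2-hydroxy-3-methylbutanedioic acid | OC(=O)[C@@H](O)[C@@H](C)C(=O)O | intermediate
21 | (2R)-2-[(2S,4S)-2-tert-butyl-5-oxo-1,3-dioxolan-4-yl]propanoic acid (cis dioxolanone) | O=C1O[C@@H](C(C)(C)C)O[C@H]1[C@@H](C)C(=O)O | intermediate
22 | dilithium enolate carboxylate of 21 | [Li+].[Li+].[O-]C1=C([C@@H](C)C(=O)[O-])O[C@H](C(C)(C)C)O1 | intermediate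
23 | aldol adduct as 9-O-triethylsilyl ether and triethylsilyl ester | C=C[C@@H](O[Si](CC)(CC)CC)[C@]1(C)[C@H]([C@@H](C)[C@@H](O[Si](C)(C)C(C)(C)C)[C@@H]2O[C@H]12)[C@@H](O[Si](CC)(CC)CC)[C@]3(O[C@H](C(C)(C)C)OC3=O)[C@@H](C)C(=O)O[Si](CC)(CC)CC | intermediate
24 | aldol acid: 9-O-triethylsilyl ether, C8 as quaternary dioxolanone carbon (aldehyde carbon trans to tert-butyl), free C19 acid | C=C[C@@H](O[Si](CC)(CC)CC)[C@]1(C)[C@H]([C@@H](C)[C@@H](O[Si](C)(C)C(C)(C)C)[C@@H]2O[C@H]12)[C@@H](O[Si](CC)(CC)CC)[C@]3(O[C@H](C(C)(C)C)OC3=O)[C@@H](C)C(=O)O | intermediate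
25 | prop-2-yn-1-ol | C#CCO | starting material
26 | (Z)-vinylmagnesium bromide alkoxide from carbomagnesiation of 25 | Br[Mg]OC/C(C)=C\[Mg]Br | intermediate
27 | (Z)-3-iodo-2-methylprop-2-en-1-ol | OC/C(C)=C\I | intermediate
28 | (Z)-3-iodo-2-methylprop-2-enal | O=C/C(C)=C\I | intermediate
29 | (Z)-1-iodo-2-methylbuta-1,3-diene | C=C/C(C)=C\I | intermediate
30 | [(1Z)-2-methylbuta-1,3-dien-1-yl]lithium | [Li]/C=C(C)\C=C | intermediate
31 | C7 (Z)-dienone with free tertiary 8-hydroxyl and C19 acid | C=C[C@@H](O[Si](CC)(CC)CC)[C@]1(C)[C@H]([C@@H](C)[C@@H](O[Si](C)(C)C(C)(C)C)[C@@H]2O[C@H]12)[C@@H](O[Si](CC)(CC)CC)[C@@](O)(C(=O)/C=C(C)\C=C)[C@@H](C)C(=O)O | intermediate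
32 | anti 7,8-dihydroxy acid | C=C[C@@H](O[Si](CC)(CC)CC)[C@]1(C)[C@H]([C@@H](C)[C@@H](O[Si](C)(C)C(C)(C)C)[C@@H]2O[C@H]12)[C@@H](O[Si](CC)(CC)CC)[C@@](O)([C@@H](O)/C=C(C)\C=C)[C@@H](C)C(=O)O | intermediate
33 | γ-lactone (C19 to O7) with 2,9-bis(triethylsilyl) and 12-tert-butyldimethylsilyl ethers | C=C[C@@H](O[Si](CC)(CC)CC)[C@]1(C)[C@H]([C@@H](C)[C@@H](O[Si](C)(C)C(C)(C)C)[C@@H]2O[C@H]12)[C@@H](O[Si](CC)(CC)CC)[C@]3(O)[C@@H](C)C(=O)O[C@H]3/C=C(C)\C=C | intermediate
34 | seco tetraol lactone (2,8,9,12-tetrol) | C=C[C@@H](O)[C@]1(C)[C@H]([C@@H](C)[C@@H](O)[C@@H]2O[C@H]12)[C@@H](O)[C@]3(O)[C@@H](C)C(=O)O[C@H]3/C=C(C)\C=C | intermediate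
35 | macrocyclic (3Z,5Z)-diene tetraol (briarane skeleton, 13α,14α-epoxide) | O[C@@H]1/C=C\C(C)=C/[C@@H]2OC(=O)[C@H](C)[C@@]2(O)[C@H](O)[C@H]3[C@@H](C)[C@@H](O)[C@@H]4O[C@@H]4[C@@]31C | intermediate
36 | cis 3,4-epoxide of 35 (oxygen syn to the 2-hydroxyl) | O[C@@H]1[C@@H]5O[C@@H]5/C(C)=C\[C@@H]2OC(=O)[C@H](C)[C@@]2(O)[C@H](O)[C@H]3[C@@H](C)[C@@H](O)[C@@H]4O[C@@H]4[C@@]31C | intermediate
37 | 2,9,12-triacetate of 36, (5Z)-olefin, free 8-hydroxyl | CC(=O)O[C@@H]1[C@@H]5O[C@@H]5/C(C)=C\[C@@H]2OC(=O)[C@H](C)[C@@]2(O)[C@H](OC(C)=O)[C@H]3[C@@H](C)[C@@H](OC(C)=O)[C@@H]4O[C@@H]4[C@@]31C | intermediate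
38 | CNP0229305.1 | C=C1[C@H]2O[C@H]2[C@@H](OC(C)=O)[C@]2(C)[C@H]([C@@H](C)[C@@H](OC(C)=O)[C@@H]3O[C@@H]32)[C@@H](OC(C)=O)[C@]2(O)[C@@H](C)C(=O)O[C@H]2[C@H]1Cl | target

**Step count.** 28 steps in total; the longest linear sequence is 22 steps (steps 1–14, 18, 22–28).

**Steps most likely to fail**

Step 5 (proposed method). What may go wrong is loss of enantiofacial control, or desilylation of the pyrone and loss of CO2 from the adduct under the strong Lewis acid. The fallback sets out from 5 and 6 and comes back at 8. Heating 5 with 6 in toluene at 70 °C without catalyst (the established thermal pyrone Diels–Alder reaction) should give the racemic endo adduct F1. Methanolysis as in step 6 gives the racemic hydroxy ester F2. Candida antarctica lipase B with vinyl acetate should then, by the usual empirical rule for secondary alcohols, acetylate the 13R enantiomer to the acetate of the mirror-image alcohol F3 and leave 8, which is separated and continues at step 7.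

Step 18. What may go wrong is proton transfer from the α-branched aldehyde to the basic enolate (enolisation and epimerisation at C10) and retro-aldol reversal between two hindered partners. The fallback sets out from 21 and 16 and comes back at 24. Compound 21 is converted with LiN(SiMe3)2 and Et3SiCl into the bis(triethylsilyl) ketene acetal ester F4. F4 is added to 16 with catalytic Et3SiOTf in CH2Cl2 at −78 °C (Mukaiyama aldol through an open transition state under non-basic conditions, with the same trans-to-tert-butyl and Felkin–Anh preferences). Silyl transfer gives 23, and aqueous work-up gives 24.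

Step 28. What may go wrong is chlorination from the wrong face of the olefin, chlorohydrin formation, or acid-induced opening of the vinyl epoxide. The fallback sets out from 37 and comes back at 38. SeO2 (cat.) with t-BuOOH oxidises the C16 methyl group to the primary allylic alcohol F5. SOCl2 in Et2O at 0 °C without base then collapses the chlorosulfite with allylic transposition, placing chlorine on C6 and the double bond at C5=C16.

**Further compounds**

F1 | step 5 | racemic endo cycloadduct (7 and its mirror image) | O=C[C@@]1(C)C[C@@H]2OC(=O)[C@H]1C(C)=C2O[Si](C)(C)C(C)(C)C.O=C[C@]1(C)C[C@H]2OC(=O)[C@@H]1C(C)=C2O[Si](C)(C)C(C)(C)C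
F2 | step 5 | racemic hydroxy ester (8 and its mirror image) | O=C[C@]1(C)[C@H](C(C)=C(O[Si](C)(C)C(C)(C)C)[C@@H](O)C1)C(=O)OC.O=C[C@@]1(C)[C@@H](C(C)=C(O[Si](C)(C)C(C)(C)C)[C@H](O)C1)C(=O)OC
F3 | step 5 | 13-O-acetate of the mirror image of 8 | O=C[C@@]1(C)[C@@H](C(C)=C(O[Si](C)(C)C(C)(C)C)[C@H](OC(C)=O)C1)C(=O)OC
F4 | step 18 | bis(triethylsilyl) ketene acetal ester of 21 | C[C@@H](C(=O)O[Si](CC)(CC)CC)C1=C(O[Si](CC)(CC)CC)O[C@@H](C(C)(C)C)O1
F5 | step 28 | 16-hydroxy derivative of 37 | CC(=O)O[C@@H]1[C@@H]5O[C@@H]5/C(CO)=C\[C@@H]2OC(=O)[C@H](C)[C@@]2(O)[C@H](OC(C)=O)[C@H]3[C@@H](C)[C@@H](OC(C)=O)[C@@H]4O[C@@H]4[C@@]31C
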